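**Plan**

Locants used below (daucane numbering): C1 = quaternary ring-fusion carbon bearing CH3; C2, C3 = CH2 of the five-membered ring; C4 = C(OH)(i-Pr); C5 = ring-fusion CH; C6 = ester carbon; C7 = CH2; C8(CH3)=C9; C10 = CH2.
Cuts, in order: the C6–O acyl bond, C6–H, C4–isopropyl, then C4–C5 together with C1–CH3 (this opens the five-membered ring), then C5 itself (one-carbon ring expansion), back to the benzene ring of 7-methylcoumarin, whose lactone already holds C2, C3, C4 and the oxygenation at C6.
Forward: Birch dearomatization of the arene and dibromocarbene ring expansion make the seven-membered ring first (10); the five-membered ring closes last (step 6); isopropyl, hydride and the ester follow.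
Enabling feature: in 10, C1 is the β-carbon of the C6 cycloheptenone and carries the C2–C3–C4 ester, so 1,4-addition of CH3 at C1 creates the C5 enolate five atoms from the acyl carbon C4 and the ring C1–C2–C3–C4–C5 closes by Dieckmann condensation.
Stereochemistry: C1 from the chiral copper catalyst; C4 by nucleophile attack anti to the angular methyl; C5 by protonation to the trans ring fusion; C6 by hydroxyl-directed hydride delivery.

Key step: step 6

Assumption: the phosphoramidite antipode that delivers CH3 to the Si face of C1 is taken to be the (R,R) ligand written in step 6; its mirror image is used if the sense of induction is the opposite.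

**Route**

Step 1
Reactants: 1 7-methylcoumarin
Product: 2 7-methylchroman-2-one
Conditions: H2 (1 atm), 10% Pd/C, EtOAc, rt
Reagents that add atoms: none
Why: Heterogeneous catalytic hydrogenation should reduce the conjugated lactone C=C of the coumarin far faster than the benzene ring; no stereocentre is formed.

Step 2
Reactants: 2 7-methylchroman-2-one
Product: 4 3-(2-methoxy-4-methylphenyl)propanoic acid, via disodium phenoxide carboxylate 3 (not isolated)
Conditions: NaOH, H2O, 60 °C; Me2SO4, 40 °C; NaOH, reflux; then HCl (aq)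
Reagents that add atoms: sodium hydroxide [Na+].[OH-]; dimethyl sulfate COS(=O)(=O)OC
Why: Saponification opens the aryl lactone, the phenoxide is O-methylated (Williamson ether synthesis), and the final hydroxide treatment returns any methyl ester to the carboxylate, so the acid should be obtained on acidification.

Step 3
Reactants: 4 3-(2-methoxy-4-methylphenyl)propanoic acid
Product: 6 methyl 3-(2-methoxy-4-methylcyclohexa-1,4-dien-1-yl)propanoate, via lithium dienyl carboxylate 5 (not isolated)
Conditions: Li, NH3 (l), t-BuOH, THF, −78 to −33 °C; NH3 evaporated; MeI, DMF, rt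
Reagents that add atoms: iodomethane CI
Why: Birch reduction should place the two sp3 carbons at the unsubstituted positions ortho and meta to OCH3, so that methoxy, alkyl and methyl all stay on double bonds while the carboxylate is untouched, and the carboxylate is then O-alkylated without acid, which the enol ether would not survive.

Step 4
Reactants: 6 methyl 3-(2-methoxy-4-methylcyclohexa-1,4-dien-1-yl)propanoate
Product: 8 methyl 3-(2-bromo-3,3-dimethoxy-5-methylcyclohepta-1,5-dien-1-yl)propanoate, via dibromocyclopropane 7 (not isolated)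
Conditions: CHBr3, KOtBu, pentane, −30 to 0 °C; then K2CO3, MeOH, 60 °C
Reagents that add atoms: bromoform BrC(Br)Br; methanol CO
Why: Electrophilic dibromocarbene should add to the tetrasubstituted enol ether rather than to the trisubstituted alkene, and the adduct then ionises with disrotatory cyclopropane opening to an oxygen-stabilised 2-bromoallyl cation that methanol captures as the dimethyl ketal (cyclopropyl–allyl ring expansion); the ketal cannot enolise, which blocks loss of HBr to a tropone.

Step 5
Reactants: 8 methyl 3-(2-bromo-3,3-dimethoxy-5-methylcyclohepta-1,5-dien-1-yl)propanoate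
Product: 10 methyl 3-(5-methyl-3-oxocyclohepta-1,5-dien-1-yl)propanoate, via dimethyl ketal 9 (not isolated)
Conditions: Bu3SnH, AIBN (cat.), benzene, 80 °C; then PPTS, acetone–H2O, rt
Reagents that add atoms: water O
Why: Radical-chain hydrodebromination of the vinyl bromide followed by mild acid hydrolysis of the allylic ketal should give the 3-substituted cycloheptadienone under conditions too mild to move the skipped C8=C9 double bond into conjugation.

Step 6
Reactants: 10 methyl 3-(5-methyl-3-oxocyclohepta-1,5-dien-1-yl)propanoate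
Product: 12 (8aR)-4-hydroxy-6,8a-dimethyl-1,2,5,8-tetrahydroazulen-3(8aH)-one (enol form of the bicyclic 1,3-diketone), via dimethylaluminium enolate 11 (not isolated)
Conditions: AlMe3, Cu(O2CC4H3S) (copper thiophene-2-carboxylate, monovalent copper, cat.), O,O′-(biphenyl-2,2′-diyl) N,N-bis[(R)-1-phenylethyl]phosphoramidite (cat.), Et2O, −30 °C; then MeLi, THF, −78 to 0 °C; HCl (1 M), 0 °C
Reagents that add atoms: trimethylaluminium C[Al](C)C
Why: A chiral methylcopper species formed from AlMe3 and the copper–phosphoramidite complex binds the enone of 10 and delivers CH3 to the Si face of the β-carbon C1 through a trivalent copper σ-alkyl intermediate and reductive elimination, which gives the C5=C6 aluminium enolate 11 regiospecifically; MeLi converts it into the more nucleophilic aluminate enolate, whose C5 attacks the ester carbonyl C4 held on C1. The closest known reaction types are the copper-catalysed asymmetric conjugate addition of trialkylaluminium reagents to 3-substituted cycloalk-2-enones, which creates quaternary centres, and the tandem conjugate addition–Dieckmann trapping of a metal enolate by a tethered ester. The five-membered ring closes in the 5-(enolexo)-exo-trig mode, and loss of methoxide leaves the β-diketonate, so C4 and C5 carry no stereochemistry at this stage. The only new stereocentre, quaternary C1 (R), is set by the ligand on copper, since the substrate is achiral. The step needs 1,4- over 1,2-addition (soft organocopper; ketone and ester are inert to AlMe3 at −30 °C), an enolate that is never protonated before ring closure, and no migration of the skipped C8=C9 alkene (no free base is present, and the product stays as its diketonate until the cold acidic quench).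

Step 7
Reactants: 12 (8aR)-4-hydroxy-6,8a-dimethyl-1,2,5,8-tetrahydroazulen-3(8aH)-one
Product: 13 (8aR)-4-[(tert-butyldimethylsilyl)oxy]-6,8a-dimethyl-1,2,5,8-tetrahydroazulen-3(8aH)-one
Conditions: TBSOTf, Et3N, CH2Cl2, 0 °C to rt
Reagents that add atoms: tert-butyldimethylsilyl trifluoromethanesulfonate CC(C)(C)[Si](C)(C)OS(=O)(=O)C(F)(F)F
Why: O-Silylation of the enolised β-diketone under equilibrating conditions (1,5 O-to-O silyl shift) should favour the isomer whose enol ether double bond is exocyclic to the five-membered ring and endocyclic in the seven-membered ring, which leaves the cyclopentanone carbonyl C4 as the only free ketone.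

Step 8
Reactants: 13 (8aR)-4-[(tert-butyldimethylsilyl)oxy]-6,8a-dimethyl-1,2,5,8-tetrahydroazulen-3(8aH)-one
Product: 16 (3R,3aR,8aR)-3-hydroxy-6,8a-dimethyl-3-(propan-2-yl)-1,2,3,3a,8,8a-hexahydroazulen-4(5H)-one, via chloromagnesium alkoxide 14 (not isolated), via hydroxy silyl enol ether 15 (not isolated)
Conditions: i-PrMgCl, CeCl3, THF, −78 °C; AcOH, −78 °C; then Bu4NF, AcOH, THF, 0 °C
Reagents that add atoms: isopropylmagnesium chloride CC(C)[Mg]Cl
Why: The organocerium reagent should add 1,2 to the vinylogous-ester carbonyl C4 at −78 °C, where silyl migration is frozen, from the face opposite the pseudoaxial angular methyl on C1 (hydroxyl cis to CH3, isopropyl trans), and the cold AcOH quench followed by buffered fluoride unmasks the C6 ketone with protonation of C5 anti to the methyl and oxygen substituents, giving the trans ring fusion, which should also be the more stable C5 epimer because isopropyl and C6 are then trans on the five-membered ring.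

Step 9
Reactants: 16 (3R,3aR,8aR)-3-hydroxy-6,8a-dimethyl-3-(propan-2-yl)-1,2,3,3a,8,8a-hexahydroazulen-4(5H)-one
Product: 17 (3R,3aS,4S,8aR)-6,8a-dimethyl-3-(propan-2-yl)-1,2,3,3a,4,5,8,8a-octahydroazulene-3,4-diol (jaeschkeanadiol)
Conditions: Me4NBH(OAc)3, MeCN–AcOH, −25 °C
Reagents that add atoms: none
Why: In this hydroxyl-directed triacetoxyborohydride reduction the tertiary C4 hydroxyl should exchange onto boron and deliver hydride intramolecularly to the face of the C6 carbonyl that carries the angular methyl, which gives the C6 alcohol anti to the directing oxygen (S at C6), under weakly acidic conditions that neither retro-aldolise the β-hydroxy ketone nor move the β,γ double bond.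

Step 10
Reactants: 17 jaeschkeanadiol; 18 4-acetoxybenzoyl chloride
Product: 19 (3R,3aS,4S,8aR)-3-hydroxy-6,8a-dimethyl-3-(propan-2-yl)-1,2,3,3a,4,5,8,8a-octahydroazulen-4-yl 4-acetoxybenzoate
Conditions: pyridine, DMAP (cat.), CH2Cl2, 0 °C to rt
Reagents that add atoms: 4-acetoxybenzoyl chloride CC(=O)Oc1ccc(C(=O)Cl)cc1
Why: DMAP-catalysed acylation with an acid chloride should esterify the secondary C6 alcohol, while the hindered tertiary C4 alcohol does not react.

Step 11
Reactants: 19 (3R,3aS,4S,8aR)-3-hydroxy-6,8a-dimethyl-3-(propan-2-yl)-1,2,3,3a,4,5,8,8a-octahydroazulen-4-yl 4-acetoxybenzoate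
Product: 20 ferutinine
Conditions: pyrrolidine, CH2Cl2, 0 °C
Reagents that add atoms: none
Why: Aminolysis of the aryl acetate by pyrrolidine should be much faster than attack at the hindered secondary alkyl benzoate, so only the phenol is set free.

**Compound list**

1 | 7-methylcoumarin (7-methyl-2H-chromen-2-one) | Cc1ccc2ccc(=O)oc2c1 | starting material
2 | 7-methylchroman-2-one | Cc1ccc2CCC(=O)Oc2c1 | intermediate
3 | disodium 3-(4-methyl-2-oxidophenyl)propanoate | Cc1ccc(CCC(=O)[O-])c([O-])c1.[Na+].[Na+] | intermediate
4 | 3-(2-methoxy-4-methylphenyl)propanoic acid | COc1cc(C)ccc1CCC(=O)O | intermediate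
5 | lithium 3-(2-methoxy-4-methylcyclohexa-1,4-dien-1-yl)propanoate | COC1=C(CCC(=O)[O-])CC=C(C)C1.[Li+] | intermediate
6 | methyl 3-(2-methoxy-4-methylcyclohexa-1,4-dien-1-yl)propanoate | COC(=O)CCC1=C(OC)CC(C)=CC1 | intermediate
7 | methyl 3-(7,7-dibromo-1-methoxy-3-methylbicyclo[4.1.0]hept-3-en-6-yl)propanoate (racemic, cis ring fusion) | COC(=O)CCC12CC=C(C)CC1(OC)C2(Br)Br | intermediate
8 | methyl 3-(2-bromo-3,3-dimethoxy-5-methylcyclohepta-1,5-dien-1-yl)propanoate | COC(=O)CCC1=C(Br)C(OC)(OC)CC(C)=CC1 | intermediate
9 | methyl 3-(3,3-dimethoxy-5-methylcyclohepta-1,5-dien-1-yl)propanoate | COC(=O)CCC1=CC(OC)(OC)CC(C)=CC1 | intermediate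
10 | methyl 3-(5-methyl-3-oxocyclohepta-1,5-dien-1-yl)propanoate | COC(=O)CCC1=CC(=O)CC(C)=CC1 | intermediate
11 | dimethylaluminium (3R)-3-(3-methoxy-3-oxopropyl)-3,6-dimethylcyclohepta-1,5-dien-1-olate | CC1=CC[C@@](C)(CCC(=O)OC)C=C(O[Al](C)C)C1 | intermediate
12 | (8aR)-4-hydroxy-6,8a-dimethyl-1,2,5,8-tetrahydroazulen-3(8aH)-one (enol form of the 3,4-dione) | CC1=CC[C@@]2(C)CCC(=O)C2=C(O)C1 | intermediate
13 | (8aR)-4-[(tert-butyldimethylsilyl)oxy]-6,8a-dimethyl-1,2,5,8-tetrahydroazulen-3(8aH)-one | CC1=CC[C@@]2(C)CCC(=O)C2=C(O[Si](C)(C)C(C)(C)C)C1 | intermediate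
14 | chloromagnesium (3R,8aR)-4-[(tert-butyldimethylsilyl)oxy]-6,8a-dimethyl-3-(propan-2-yl)-1,2,3,5,8,8a-hexahydroazulen-3-olate | CC1=CC[C@@]2(C)CC[C@@](O[Mg]Cl)(C(C)C)C2=C(O[Si](C)(C)C(C)(C)C)C1 | intermediate
15 | (3R,8aR)-4-[(tert-butyldimethylsilyl)oxy]-6,8a-dimethyl-3-(propan-2-yl)-1,2,3,5,8,8a-hexahydroazulen-3-ol | CC1=CC[C@@]2(C)CC[C@@](O)(C(C)C)C2=C(O[Si](C)(C)C(C)(C)C)C1 | intermediate
16 | (3R,3aR,8aR)-3-hydroxy-6,8a-dimethyl-3-(propan-2-yl)-1,2,3,3a,8,8a-hexahydroazulen-4(5H)-one | CC1=CC[C@@]2(C)CC[C@@](O)(C(C)C)[C@@H]2C(=O)C1 | intermediate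
17 | (3R,3aS,4S,8aR)-6,8a-dimethyl-3-(propan-2-yl)-1,2,3,3a,4,5,8,8a-octahydroazulene-3,4-diol (jaeschkeanadiol) | CC1=CC[C@@]2(C)CC[C@@](O)(C(C)C)[C@@H]2[C@@H](O)C1 | intermediate
18 | 4-acetoxybenzoyl chloride | CC(=O)Oc1ccc(C(=O)Cl)cc1 | starting material
19 | (3R,3aS,4S,8aR)-3-hydroxy-6,8a-dimethyl-3-(propan-2-yl)-1,2,3,3a,4,5,8,8a-octahydroazulen-4-yl 4-acetoxybenzoate | CC1=CC[C@@]2(C)CC[C@@](O)(C(C)C)[C@@H]2[C@@H](OC(=O)c2ccc(OC(C)=O)cc2)C1 | intermediate
20 | ferutinine, (3R,3aS,4S,8aR)-3-hydroxy-6,8a-dimethyl-3-(propan-2-yl)-1,2,3,3a,4,5,8,8a-octahydroazulen-4-yl 4-hydroxybenzoate | CC1=CC[C@@]2(C)CC[C@@](O)(C(C)C)[C@@H]2[C@@H](OC(=O)c2ccc(O)cc2)C1 | target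

**Count and risks**

Total step count: 11. Longest linear sequence: 11 steps (1 to 20); 18 is used as purchased.

Steps most likely to fail:

Step 6. The aluminium enolate may be too weak a nucleophile to acylate, MeLi may attack the ester before it activates the enolate, the Lewis acid may draw the skipped diene into conjugation, and the enantioselectivity on a seven-membered dienone is open. Fallback: setting out from 10, the conjugate addition is run alone and the aluminium enolate is silylated with Me3SiOTf to the isolable, regiodefined silyl enol ether methyl 3-[(1R)-1,5-dimethyl-3-(trimethylsilyloxy)cyclohepta-2,5-dien-1-yl]propanoate F1. MeLi (THF, 0 °C) then frees the lithium enolate, which should undergo the Dieckmann closure on warming, and acidic work-up returns the route to 12.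

Step 8. The basic reagent may deprotonate C3 instead of adding, may attack C4 from the face of the angular methyl (C4 epimer), or the silyl group may migrate to the new alkoxide and trigger E1cB loss of the C4 oxygen. Fallback: setting out from 13, 2-propenylmagnesium bromide with CeCl3 (a smaller, less basic sp2 nucleophile) and a cold AcOH quench should give the isopropenyl carbinol (3R,8aR)-4-[(tert-butyldimethylsilyl)oxy]-6,8a-dimethyl-3-(prop-1-en-2-yl)-1,2,3,5,8,8a-hexahydroazulen-3-ol F2. Buffered fluoride should give the hydroxy ketone (3S,3aR,8aR)-3-hydroxy-6,8a-dimethyl-3-(prop-1-en-2-yl)-1,2,3,3a,8,8a-hexahydroazulen-4(5H)-one F3, and hydrogenation with RhCl(PPh3)3 (H2, benzene) should saturate only the 1,1-disubstituted double bond and return the route to 16.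

Step 9. The hindered tertiary hydroxyl may fail to exchange onto boron, so that hydride arrives undirected from the less hindered face, opposite the angular methyl, and the C6 epimer forms. Fallback: setting out from 16, NaBH4 (MeOH, −20 °C) is used on purpose to give the C6 epimer (3R,3aS,4R,8aR)-6,8a-dimethyl-3-(propan-2-yl)-1,2,3,3a,4,5,8,8a-octahydroazulene-3,4-diol F4. Mitsunobu esterification (PPh3, DIAD, 4-acetoxybenzoic acid, THF) then inverts C6 and returns the route to 19.

Further compounds
F1 | step 6 | methyl 3-[(1R)-1,5-dimethyl-3-(trimethylsilyloxy)cyclohepta-2,5-dien-1-yl]propanoate | CC1=CC[C@@](C)(CCC(=O)OC)C=C(O[Si](C)(C)C)C1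
F2 | step 8 | (3R,8aR)-4-[(tert-butyldimethylsilyl)oxy]-6,8a-dimethyl-3-(prop-1-en-2-yl)-1,2,3,5,8,8a-hexahydroazulen-3-ol | CC1=CC[C@@]2(C)CC[C@@](O)(C(C)=C)C2=C(O[Si](C)(C)C(C)(C)C)C1
F3 | step 8 | (3S,3aR,8aR)-3-hydroxy-6,8a-dimethyl-3-(prop-1-en-2-yl)-1,2,3,3a,8,8a-hexahydroazulen-4(5H)-one | CC1=CC[C@@]2(C)CC[C@@](O)(C(C)=C)[C@@H]2C(=O)C1
F4 | step 9 | (3R,3aS,4R,8aR)-6,8a-dimethyl-3-(propan-2-yl)-1,2,3,3a,4,5,8,8a-octahydroazulene-3,4-diol | CC1=CC[C@@]2(C)CC[C@@](O)(C(C)C)[C@@H]2[C@H](O)C1
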